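**Retrosynthetic overview**

1. Locants: upper unit C2–C8a (rings A, B, C), lower unit C2′–C8a′ (rings D, E, F). The target is traced back through global debenzylation, galloylation of O3/O3′ and removal of two O-allyl groups to a protected procyanidin B2.
2. Feature: ring D (C4a′–C5′–C6′–C7′–C8′–C8a′) is a phloroglucinol ring holding C4 of the upper unit at C8′ and ring F through C4a′ (to C4′) and C8a′ (to O1′). It is opened at C6′–C7′ (Claisen) to a dihydropyran ring F with an acetyl group (C5′, C6′) on C4a′ and a CH(C4)CO2Me arm (C8′, C7′) on C8a′, so the 4→8 linkage is fixed before ring D exists.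
3. C4–C8′ comes from a vinylogous Mukaiyama alkylation of the ring-F keto ester by the C4 cation of DDQ-activated, benzylated (−)-epicatechin (rings A, B, C from the chiral pool).
4. The ring-F keto ester comes from methanolysis of a bicyclic 2-pyranone, which decides that O1′ sits on C8a′ and not on C5′. The pyranone comes from two dianion reactions of methyl acetoacetate; C2′/C3′ come from an Evans glycolate aldol with 3,4-bis(benzyloxy)benzaldehyde (ring E).
5. Ring order: A/B/C and E are given; then the 2-pyranone, ring F, ring D.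

Key step: step 15

Assumption: O3 and O3′ are carried as allyl ethers (stable to every base used, no silyl migration next to the C2′ alkoxide, removed together); 3,4-bis(benzyloxy)benzaldehyde, 2-(allyloxy)acetic acid and 3,4,5-tris(benzyloxy)benzoic acid are taken as purchasable.

Step 1
Reactants: 1 (−)-epicatechin
Product: 2 tetra-O-benzylepicatechin
Conditions: BnBr, K2CO3, DMF, 0 °C → rt
Reagents that add atoms: benzyl bromide, BrCc1ccccc1
Why: Williamson etherification of the four phenols with a carbonate base leaves the secondary 3-OH free, and the mild conditions avoid epimerisation at C2.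

Step 2
Reactants: 2 tetra-O-benzylepicatechin
Product: 3 4β-(2-ethoxyethoxy)-tetra-O-benzylepicatechin
Conditions: DDQ, EtOCH2CH2OH, CH2Cl2, rt
Reagents that add atoms: 2-ethoxyethanol, CCOCCO
Why: Oxidative benzylic C–H etherification: DDQ removes hydride from C4 (activated by the 5,7-dialkoxy ring A) and the cation is trapped by the alcohol on the face trans to the 3-OH, setting the 4β ether.

Step 3
Reactants: 3 4β-(2-ethoxyethoxy)-tetra-O-benzylepicatechin
Product: 4 3-O-allyl-4β-(2-ethoxyethoxy)-tetra-O-benzylepicatechin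
Conditions: NaH, allyl bromide, DMF, 0 °C → rt
Reagents that add atoms: allyl bromide, C=CCBr
Why: Williamson allylation of the secondary alkoxide; the C4 ether and the benzyl ethers are stable to base.

Step 4
Reactants: 5 2-(allyloxy)acetic acid; 6 (S)-4-benzyloxazolidin-2-one
Product: 8 (S)-3-[2-(allyloxy)acetyl]-4-benzyloxazolidin-2-one, via mixed pivalic anhydride 7 (not isolated)
Conditions: t-BuCOCl, Et3N, THF, −20 °C; then 6, LiCl, rt
Reagents that add atoms: none
Why: N-acylation of the oxazolidinone through a mixed anhydride, in which the unhindered glycolyl carbonyl is attacked in preference to the pivaloyl carbonyl.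

Step 5
Reactants: 8 (S)-3-[2-(allyloxy)acetyl]-4-benzyloxazolidin-2-one; 9 3,4-bis(benzyloxy)benzaldehyde
Product: 12 (S)-3-[(2S,3R)-2-(allyloxy)-3-[3,4-bis(benzyloxy)phenyl]-3-hydroxypropanoyl]-4-benzyloxazolidin-2-one, via dibutylboron enolate 10 (not isolated), via boron aldolate 11 (not isolated)
Conditions: Bu2BOTf, Et3N, CH2Cl2, −78 → 0 °C; 9, −78 → 0 °C; pH 7 buffer, MeOH, H2O2, 0 °C
Reagents that add atoms: none
Why: Evans syn-aldol reaction: the (Z)-boron enolate reacts through a Zimmerman–Traxler chair on the face away from the auxiliary benzyl group, setting the carbinol carbon (future C2′) and the allyloxy carbon (future C3′) in the syn relationship that becomes 2′,3′-cis in ring F.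

Step 6
Reactants: 12 aldol adduct
Product: 13 (S)-3-[(2S,3R)-2-(allyloxy)-3-[3,4-bis(benzyloxy)phenyl]-3-(triethylsilyloxy)propanoyl]-4-benzyloxazolidin-2-one
Conditions: Et3SiCl, imidazole, DMF, 0 °C → rt
Reagents that add atoms: chlorotriethylsilane, CC[Si](Cl)(CC)CC
Why: Silylation of the secondary benzylic alcohol blocks retro-aldol cleavage and keeps this oxygen silent through the two dianion steps, while remaining removable by mild acid.

Step 7
Reactants: 13 silylated aldol adduct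
Product: 14 (2R,3R)-2-(allyloxy)-3-[3,4-bis(benzyloxy)phenyl]-3-(triethylsilyloxy)propan-1-ol
Conditions: LiBH4, MeOH (1 equiv), THF, 0 °C
Reagents that add atoms: none
Why: Reductive cleavage of the N-acyloxazolidinone by hydride addition to the exocyclic carbonyl gives the primary alcohol without touching the two stereocentres and returns the auxiliary.

Step 8
Reactants: 14 primary alcohol
Product: 15 [(1R,2S)-2-(allyloxy)-1-[3,4-bis(benzyloxy)phenyl]-3-iodopropoxy]triethylsilane
Conditions: I2, PPh3, imidazole, CH2Cl2, 0 °C → rt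
Reagents that add atoms: iodine, II
Why: Appel-type iodination; iodide displaces the alkoxyphosphonium group at the primary carbon by SN2.

Step 9
Reactants: 15 iodide; 16 methyl acetoacetate
Product: 18 methyl (6R,7R)-6-(allyloxy)-7-[3,4-bis(benzyloxy)phenyl]-3-oxo-7-(triethylsilyloxy)heptanoate, via acetoacetate dianion 17 (not isolated)
Conditions: 16, LiN(iPr)2 (2.1 equiv), THF, 0 °C; then 15, DMPU, 0 °C → rt
Reagents that add atoms: none
Why: γ-Alkylation of a β-keto ester dianion: the terminal carbanion is the most nucleophilic site and displaces the primary iodide (SN2), forming the C4′–C4a′ bond.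

Step 10
Reactants: 18 β-keto ester
Product: 20 methyl (6R,7R)-4-acetyl-6-(allyloxy)-7-[3,4-bis(benzyloxy)phenyl]-3-oxo-7-(triethylsilyloxy)heptanoate, via keto ester dianion 19 (not isolated)
Conditions: LiN(iPr)2 (2.2 equiv), THF, −78 → 0 °C; MeC(O)N(OMe)Me, −78 → 0 °C; aq NH4Cl
Reagents that add atoms: N-methoxy-N-methylacetamide, CON(C)C(C)=O
Why: γ-Acylation of a β-keto ester dianion with a Weinreb amide, whose chelated tetrahedral adduct survives until the quench and prevents over-addition, puts the acetyl group (C5′, C6′) on C4a′.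

Step 11
Reactants: 20 3,5-dioxo ester
Product: 22 5-[(2R,3R)-2-(allyloxy)-3-[3,4-bis(benzyloxy)phenyl]-3-hydroxypropyl]-4-hydroxy-6-methyl-2H-pyran-2-one, via silylated pyranone 21 (not isolated)
Conditions: DBU, toluene, 90 °C; then AcOH/THF/H2O 3:1:1, rt
Reagents that add atoms: none
Why: Base-mediated enol lactonisation of a 3,5-dioxo ester (the enol oxygen on C5′ acylated by the ester) gives the 4-hydroxy-2-pyranone, leaving one enolic OH, the one on C8a′; mild aqueous acid then removes the triethylsilyl group.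

Step 12
Reactants: 22 hydroxy pyranone
Product: 24 (2R,3R)-3-(allyloxy)-2-[3,4-bis(benzyloxy)phenyl]-5-methyl-3,4-dihydro-2H,7H-pyrano[4,3-b]pyran-7-one, via pyranone tosylate 23 (not isolated)
Conditions: TsCl, Et3N, CH2Cl2, 0 °C; then Cs2CO3, MeCN, rt
Reagents that add atoms: none
Why: The acidic vinylogous-acid OH is sulfonylated selectively, and the benzylic alkoxide then closes ring F by intramolecular nucleophilic vinylic substitution (6-exo-trig addition to C8a′, loss of tosylate); the C2′–O bond is never broken, so the aldol configuration is kept and the ring is 2′,3′-cis.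

Step 13
Reactants: 24 bicyclic 2-pyranone
Product: 25 methyl 2-[(2R,3R)-5-acetyl-3-(allyloxy)-2-[3,4-bis(benzyloxy)phenyl]-3,4-dihydro-2H-pyran-6-yl]acetate
Conditions: NaOMe, MeOH/THF, 0 °C; AcOH
Reagents that add atoms: sodium methoxide, [Na+].[O-]C
Why: Alkoxide acyl substitution at the enol-lactone carbonyl C7′ opens the pyranone to a dienolate that is protonated at C8′, giving the β-alkoxy enone with O1′ fixed on C8a′; any exocyclic acrylate tautomer gives the same dienol ether in step 14.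

Step 14
Reactants: 25 ring-F keto ester; 4 C4 electrophile
Product: 27 methyl 2-(3-O-allyl-tetra-O-benzylepicatechin-4β-yl)-2-[(2R,3R)-5-acetyl-3-(allyloxy)-2-[3,4-bis(benzyloxy)phenyl]-3,4-dihydro-2H-pyran-6-yl]acetate as both C8′ epimers, via silyl dienol ether 26 (not isolated)
Conditions: TBSOTf, Et3N, CH2Cl2, 0 °C; then 4, TMSOTf (cat.), CH2Cl2, −78 → −40 °C
Reagents that add atoms: none
Why: Soft enolisation removes the doubly activated C8′–H to give the silyl dienol ether, and the benzylic C4 cation released by TMSOTf is captured at the γ-terminus C8′ (vinylogous Mukaiyama-type SN1 alkylation) on the face anti to the pseudoaxial 3-O-allyl group, which sets C4 as 4β; C8′ forms as a mixture that is erased in step 15.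

Step 15
Reactants: 27 Claisen precursor
Product: 28 3,3′-di-O-allyl-hexa-O-benzylprocyanidin B2 5′,7′-diol
Conditions: NaOMe (5 equiv), MeOH/THF 2:1, 65 °C, Ar; AcOH
Reagents that add atoms: none
Why: In methanol the substrate equilibrates between its C8′ carbanion (the more acidic site, unproductive because the only ring it could close is four-membered) and the minor methyl ketone enolate at C6′, which adds to the ester carbonyl C7′; the tetrahedral intermediate expels methoxide and the cyclohexenedione enolises to the phenol, whose deprotonation makes the sequence irreversible. The closest known reaction type is the Claisen (Dieckmann) cyclisation of 3,5-dioxo esters and their 3-enol ethers to phloroglucinols and 5-alkoxyresorcinols, as in polyketide aromatisation. Ring D closes in a 6-(enolendo)-exo-trig mode, helped by the cis arrangement of the acetyl and acetate arms on the C4a′=C8a′ double bond. No stereocentre is formed and C8′ becomes aromatic, so both epimers converge. The step needs C-acylation through C6′ and not the dianion that an excess of a lithium amide in THF would give (its ester carbon would sit in an enolate and be inert), which is why a protic alkoxide medium is used; reversible O-acylation back to the 2-pyranone drains through the same anions. Regiochemistry is secured by the substrate, since O1′ is already bonded to C8a′ and C4 to C8′ so that only the 4→8 arene can form, and C2, C3, C4, C2′ and C3′ carry no acidic hydrogen.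

Step 16
Reactants: 28 diphenol
Product: 29 3,3′-di-O-allyl-octa-O-benzylprocyanidin B2
Conditions: BnBr, K2CO3, DMF, rt
Reagents that add atoms: benzyl bromide, BrCc1ccccc1
Why: Williamson benzylation of the two new ring-D phenols makes all eight phenols uniform ahead of acylation.

Step 17
Reactants: 29 bis-allyl ether
Product: 31 octa-O-benzylprocyanidin B2 with free 3-OH and 3′-OH, via bis-propenyl ether 30 (not isolated)
Conditions: [Ir(cod)(PMePh2)2]PF6 (cat., H2-activated), THF, rt; then TsOH·H2O, MeOH/CH2Cl2, rt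
Reagents that add atoms: none
Why: Iridium-catalysed isomerisation of the allyl ethers to prop-1-enyl ethers followed by mild acid hydrolysis of the enol ethers frees both secondary alcohols while the benzyl ethers stay.

Step 18
Reactants: 31 diol; 32 3,4,5-tris(benzyloxy)benzoic acid (two molecules react, one per hydroxyl)
Product: 33 octa-O-benzylprocyanidin B2 3,3′-bis[3,4,5-tris(benzyloxy)benzoate]
Conditions: 32 (3 equiv), DCC (3 equiv), DMAP, CH2Cl2, rt
Reagents that add atoms: 3,4,5-tris(benzyloxy)benzoic acid (the second molecule of 32), OC(=O)c1cc(OCc2ccccc2)c(OCc2ccccc2)c(OCc2ccccc2)c1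
Why: Steglich esterification with an excess of the acid acylates both hindered secondary alcohols through the acylpyridinium intermediate, one molecule of 32 being consumed at O3 and one at O3′, with retention at C3 and C3′.

Step 19
Reactants: 33 protected digallate
Product: 34 3,3′-digalloylprocyanidin B2
Conditions: H2 (1 atm), Pd(OH)2/C, THF/MeOH/H2O, rt
Reagents that add atoms: none
Why: Hydrogenolysis cleaves all fourteen benzyl ethers, while the gallate esters, the interflavan bond and the benzylic ring ethers should survive under neutral conditions.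

**Compound list**

1 | (−)-epicatechin, (2R,3R)-2-(3,4-dihydroxyphenyl)chromane-3,5,7-triol | O[C@@H]1Cc2c(O)cc(O)cc2O[C@@H]1c1ccc(O)c(O)c1 | starting material
2 | tetra-O-benzylepicatechin, (2R,3R)-5,7-bis(benzyloxy)-2-[3,4-bis(benzyloxy)phenyl]chroman-3-ol | O[C@@H]1Cc2c(OCc3ccccc3)cc(OCc3ccccc3)cc2O[C@@H]1c1ccc(OCc2ccccc2)c(OCc2ccccc2)c1 | intermediate
3 | 4β-(2-ethoxyethoxy)-tetra-O-benzylepicatechin (C4 ether trans to the 3-OH and to the 2-aryl group) | O[C@@H]1[C@@H](OCCOCC)c2c(OCc3ccccc3)cc(OCc3ccccc3)cc2O[C@@H]1c1ccc(OCc2ccccc2)c(OCc2ccccc2)c1 | intermediate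
4 | 3-O-allyl-4β-(2-ethoxyethoxy)-tetra-O-benzylepicatechin | C=CCO[C@@H]1[C@@H](OCCOCC)c2c(OCc3ccccc3)cc(OCc3ccccc3)cc2O[C@@H]1c1ccc(OCc2ccccc2)c(OCc2ccccc2)c1 | intermediate
5 | 2-(allyloxy)acetic acid | OC(=O)COCC=C | starting material
6 | (S)-4-benzyloxazolidin-2-one | O=C1N[C@@H](Cc2ccccc2)CO1 | starting material
7 | 2-(allyloxy)acetic pivalic anhydride (not isolated) | C=CCOCC(=O)OC(=O)C(C)(C)C | intermediate
8 | (S)-3-[2-(allyloxy)acetyl]-4-benzyloxazolidin-2-one | C=CCOCC(=O)N1[C@@H](Cc2ccccc2)COC1=O | intermediate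
9 | 3,4-bis(benzyloxy)benzaldehyde | O=Cc1ccc(OCc2ccccc2)c(OCc2ccccc2)c1 | starting material
10 | (Z)-dibutylboron enolate of 8 (not isolated) | C=CCO/C=C(\OB(CCCC)CCCC)N1[C@@H](Cc2ccccc2)COC1=O | intermediate
11 | dibutylboron aldolate of 12 (not isolated) | CCCCB(CCCC)O[C@H](c1ccc(OCc2ccccc2)c(OCc2ccccc2)c1)[C@H](OCC=C)C(=O)N1[C@@H](Cc2ccccc2)COC1=O | intermediate
12 | (S)-3-[(2S,3R)-2-(allyloxy)-3-[3,4-bis(benzyloxy)phenyl]-3-hydroxypropanoyl]-4-benzyloxazolidin-2-one | O[C@H](c1ccc(OCc2ccccc2)c(OCc2ccccc2)c1)[C@H](OCC=C)C(=O)N1[C@@H](Cc2ccccc2)COC1=O | intermediate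
13 | (S)-3-[(2S,3R)-2-(allyloxy)-3-[3,4-bis(benzyloxy)phenyl]-3-(triethylsilyloxy)propanoyl]-4-benzyloxazolidin-2-one | CC[Si](CC)(CC)O[C@H](c1ccc(OCc2ccccc2)c(OCc2ccccc2)c1)[C@H](OCC=C)C(=O)N1[C@@H](Cc2ccccc2)COC1=O | intermediate
14 | (2R,3R)-2-(allyloxy)-3-[3,4-bis(benzyloxy)phenyl]-3-(triethylsilyloxy)propan-1-ol | CC[Si](CC)(CC)O[C@H](c1ccc(OCc2ccccc2)c(OCc2ccccc2)c1)[C@H](OCC=C)CO | intermediate
15 | [(1R,2S)-2-(allyloxy)-1-[3,4-bis(benzyloxy)phenyl]-3-iodopropoxy]triethylsilane | CC[Si](CC)(CC)O[C@H](c1ccc(OCc2ccccc2)c(OCc2ccccc2)c1)[C@H](OCC=C)CI | intermediate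
16 | methyl acetoacetate | COC(=O)CC(C)=O | starting material
17 | dilithium dianion of methyl acetoacetate (not isolated) | [Li+].[Li+].COC(=O)C=C([O-])[CH2-] | intermediate
18 | methyl (6R,7R)-6-(allyloxy)-7-[3,4-bis(benzyloxy)phenyl]-3-oxo-7-(triethylsilyloxy)heptanoate | CC[Si](CC)(CC)O[C@H](c1ccc(OCc2ccccc2)c(OCc2ccccc2)c1)[C@H](OCC=C)CCC(=O)CC(=O)OC | intermediate
19 | dilithium 2,4-dianion of 18 (not isolated) | [Li+].[Li+].CC[Si](CC)(CC)O[C@H](c1ccc(OCc2ccccc2)c(OCc2ccccc2)c1)[C@H](OCC=C)C[CH-]C([O-])=CC(=O)OC | intermediate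
20 | methyl (6R,7R)-4-acetyl-6-(allyloxy)-7-[3,4-bis(benzyloxy)phenyl]-3-oxo-7-(triethylsilyloxy)heptanoate (C4 epimers and enol forms) | CC[Si](CC)(CC)O[C@H](c1ccc(OCc2ccccc2)c(OCc2ccccc2)c1)[C@H](OCC=C)CC(C(C)=O)C(=O)CC(=O)OC | intermediate
21 | 5-[(2R,3R)-2-(allyloxy)-3-[3,4-bis(benzyloxy)phenyl]-3-(triethylsilyloxy)propyl]-4-hydroxy-6-methyl-2H-pyran-2-one (not isolated) | CC[Si](CC)(CC)O[C@H](c1ccc(OCc2ccccc2)c(OCc2ccccc2)c1)[C@H](OCC=C)CC1=C(C)OC(=O)C=C1O | intermediate
22 | 5-[(2R,3R)-2-(allyloxy)-3-[3,4-bis(benzyloxy)phenyl]-3-hydroxypropyl]-4-hydroxy-6-methyl-2H-pyran-2-one | O[C@H](c1ccc(OCc2ccccc2)c(OCc2ccccc2)c1)[C@H](OCC=C)CC1=C(C)OC(=O)C=C1O | intermediate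
23 | 4-O-tosylate of 22 (not isolated) | O[C@H](c1ccc(OCc2ccccc2)c(OCc2ccccc2)c1)[C@H](OCC=C)CC1=C(C)OC(=O)C=C1OS(=O)(=O)c1ccc(C)cc1 | intermediate
24 | (2R,3R)-3-(allyloxy)-2-[3,4-bis(benzyloxy)phenyl]-5-methyl-3,4-dihydro-2H,7H-pyrano[4,3-b]pyran-7-one | C=CCO[C@@H]1CC2=C(C)OC(=O)C=C2O[C@@H]1c1ccc(OCc2ccccc2)c(OCc2ccccc2)c1 | intermediate
25 | methyl 2-[(2R,3R)-5-acetyl-3-(allyloxy)-2-[3,4-bis(benzyloxy)phenyl]-3,4-dihydro-2H-pyran-6-yl]acetate | C=CCO[C@@H]1CC(C(C)=O)=C(CC(=O)OC)O[C@@H]1c1ccc(OCc2ccccc2)c(OCc2ccccc2)c1 | intermediate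
26 | tert-butyldimethylsilyl dienol ether of 25, methyl 2-[(2R,3R)-3-(allyloxy)-2-[3,4-bis(benzyloxy)phenyl]-5-[1-(tert-butyldimethylsilyloxy)ethylidene]tetrahydropyran-6-ylidene]acetate (not isolated) | C=CCO[C@@H]1CC(=C(C)O[Si](C)(C)C(C)(C)C)C(=CC(=O)OC)O[C@@H]1c1ccc(OCc2ccccc2)c(OCc2ccccc2)c1 | intermediate
27 | methyl 2-(3-O-allyl-tetra-O-benzylepicatechin-4β-yl)-2-[(2R,3R)-5-acetyl-3-(allyloxy)-2-[3,4-bis(benzyloxy)phenyl]-3,4-dihydro-2H-pyran-6-yl]acetate (both C8′ epimers) | C=CCO[C@@H]1[C@@H](C(C(=O)OC)C2=C(C(C)=O)C[C@@H](OCC=C)[C@@H](c3ccc(OCc4ccccc4)c(OCc4ccccc4)c3)O2)c2c(OCc3ccccc3)cc(OCc3ccccc3)cc2O[C@@H]1c1ccc(OCc2ccccc2)c(OCc2ccccc2)c1 | intermediate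
28 | 3,3′-di-O-allyl-hexa-O-benzylprocyanidin B2 5′,7′-diol: 3-O-allyl-tetra-O-benzylepicatechin joined 4β→8′ to (2′R,3′R)-3′-(allyloxy)-2′-[3,4-bis(benzyloxy)phenyl]chroman-5′,7′-diol | C=CCO[C@@H]1[C@@H](c2c(O)cc(O)c3c2O[C@H](c2ccc(OCc4ccccc4)c(OCc4ccccc4)c2)[C@H](OCC=C)C3)c2c(OCc3ccccc3)cc(OCc3ccccc3)cc2O[C@@H]1c1ccc(OCc2ccccc2)c(OCc2ccccc2)c1 | intermediate
29 | 3,3′-di-O-allyl-octa-O-benzylprocyanidin B2 (all eight phenols benzylated) | C=CCO[C@@H]1[C@@H](c2c(OCc4ccccc4)cc(OCc4ccccc4)c3c2O[C@H](c2ccc(OCc4ccccc4)c(OCc4ccccc4)c2)[C@H](OCC=C)C3)c2c(OCc3ccccc3)cc(OCc3ccccc3)cc2O[C@@H]1c1ccc(OCc2ccccc2)c(OCc2ccccc2)c1 | intermediate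
30 | 3,3′-di-O-(prop-1-enyl)-octa-O-benzylprocyanidin B2 (not isolated) | CC=CO[C@@H]1[C@@H](c2c(OCc4ccccc4)cc(OCc4ccccc4)c3c2O[C@H](c2ccc(OCc4ccccc4)c(OCc4ccccc4)c2)[C@H](OC=CC)C3)c2c(OCc3ccccc3)cc(OCc3ccccc3)cc2O[C@@H]1c1ccc(OCc2ccccc2)c(OCc2ccccc2)c1 | intermediate
31 | octa-O-benzylprocyanidin B2 (free 3-OH and 3′-OH) | O[C@@H]1[C@@H](c2c(OCc4ccccc4)cc(OCc4ccccc4)c3c2O[C@H](c2ccc(OCc4ccccc4)c(OCc4ccccc4)c2)[C@H](O)C3)c2c(OCc3ccccc3)cc(OCc3ccccc3)cc2O[C@@H]1c1ccc(OCc2ccccc2)c(OCc2ccccc2)c1 | intermediate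
32 | 3,4,5-tris(benzyloxy)benzoic acid | OC(=O)c1cc(OCc2ccccc2)c(OCc2ccccc2)c(OCc2ccccc2)c1 | starting material
33 | octa-O-benzylprocyanidin B2 3,3′-bis[3,4,5-tris(benzyloxy)benzoate] | O=C(O[C@@H]1[C@@H](c2c(OCc4ccccc4)cc(OCc4ccccc4)c3c2O[C@H](c2ccc(OCc4ccccc4)c(OCc4ccccc4)c2)[C@H](OC(=O)c2cc(OCc4ccccc4)c(OCc4ccccc4)c(OCc4ccccc4)c2)C3)c2c(OCc3ccccc3)cc(OCc3ccccc3)cc2O[C@@H]1c1ccc(OCc2ccccc2)c(OCc2ccccc2)c1)c1cc(OCc2ccccc2)c(OCc2ccccc2)c(OCc2ccccc2)c1 | intermediate
34 | 3,3′-digalloylprocyanidin B2, upper unit (2R,3R,4R), lower unit (2′R,3′R) | O=C(O[C@@H]1[C@@H](c2c(O)cc(O)c3c2O[C@H](c2ccc(O)c(O)c2)[C@H](OC(=O)c2cc(O)c(O)c(O)c2)C3)c2c(O)cc(O)cc2O[C@@H]1c1ccc(O)c(O)c1)c1cc(O)c(O)c(O)c1 | target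

**Step count and risks**

Total: 19 steps. Longest linear sequence: 16 steps (steps 4–19, from 5 and 6); the three-step branch to 4 joins at step 14.

Most likely to fail:

Step 15. The substrate may rest as its C8′ carbanion so that the C6′ enolate never reaches the ester, or methoxide may exchange at C8a′ and open ring F before ring D closes. The fallback sets out from 2 and 4 and takes ring D from the chiral pool. Compound 2 is allylated (NaH, allyl bromide, DMF) to 3-O-allyl-tetra-O-benzylepicatechin F1. F1 in excess is then condensed with 4 under catalytic TMSOTf in CH2Cl2 at −78 °C, a Lewis-acid arylation of the C4 cation in which the benzylated nucleophile reacts at C8. This comes back to the route at 29.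

Step 14. Soft enolisation may take a hydrogen of the acetyl methyl group instead of C8′–H, or the hindered C4 cation may lose a proton to the flav-3-ene faster than it is captured at the ester-bearing terminus. The fallback sets out from 21 (isolated after the DBU stage of step 11) and 4 and makes the C4–C8′ bond on the pyranone. The C3 carbon of the 4-hydroxy-2-pyranone (the future C8′) is the only nucleophilic carbon of a vinylogous acid; it is alkylated by the C4 cation (catalytic TMSOTf, CH2Cl2, −78 → −20 °C) to give the 3-(flavan-4β-yl)pyranone F2. AcOH/THF/H2O removes the triethylsilyl group to give alcohol F3. TsCl/Et3N gives tosylate F4, Cs2CO3 in MeCN closes ring F to the bicyclic pyranone F5, and NaOMe in MeOH/THF at 0 °C opens the lactone to 27, where the route is rejoined.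

Step 9. SN2 displacement at the β-branched, β-alkoxy primary iodide may be slower than proton abstraction by the dianion, so that elimination to the enol ether wins. The fallback sets out from 14 and forms C4′–C4a′ by olefination. Oxidation with Dess–Martin periodinane gives (2S,3R)-2-(allyloxy)-3-[3,4-bis(benzyloxy)phenyl]-3-(triethylsilyloxy)propanal F6. Wittig olefination with methyl 3-oxo-4-(triphenylphosphoranylidene)butanoate (toluene, 60 °C) gives the (E)-enone F7. Conjugate reduction with [(Ph3P)CuH]6 in wet benzene, which leaves the allyl ether alone, gives 18.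

**Further compounds**

F1 | step 15 | 3-O-allyl-tetra-O-benzylepicatechin | C=CCO[C@@H]1Cc2c(OCc3ccccc3)cc(OCc3ccccc3)cc2O[C@@H]1c1ccc(OCc2ccccc2)c(OCc2ccccc2)c1
F2 | step 14 | 3-(3-O-allyl-tetra-O-benzylepicatechin-4β-yl)-5-[(2R,3R)-2-(allyloxy)-3-[3,4-bis(benzyloxy)phenyl]-3-(triethylsilyloxy)propyl]-4-hydroxy-6-methyl-2H-pyran-2-one | C=CCO[C@@H]1[C@@H](C2=C(O)C(C[C@@H](OCC=C)[C@H](O[Si](CC)(CC)CC)c3ccc(OCc4ccccc4)c(OCc4ccccc4)c3)=C(C)OC2=O)c2c(OCc3ccccc3)cc(OCc3ccccc3)cc2O[C@@H]1c1ccc(OCc2ccccc2)c(OCc2ccccc2)c1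
F3 | step 14 | desilylated alcohol of F2 | C=CCO[C@@H]1[C@@H](C2=C(O)C(C[C@@H](OCC=C)[C@H](O)c3ccc(OCc4ccccc4)c(OCc4ccccc4)c3)=C(C)OC2=O)c2c(OCc3ccccc3)cc(OCc3ccccc3)cc2O[C@@H]1c1ccc(OCc2ccccc2)c(OCc2ccccc2)c1
F4 | step 14 | 4-O-tosylate of F3 | C=CCO[C@@H]1[C@@H](C2=C(OS(=O)(=O)c3ccc(C)cc3)C(C[C@@H](OCC=C)[C@H](O)c3ccc(OCc4ccccc4)c(OCc4ccccc4)c3)=C(C)OC2=O)c2c(OCc3ccccc3)cc(OCc3ccccc3)cc2O[C@@H]1c1ccc(OCc2ccccc2)c(OCc2ccccc2)c1
F5 | step 14 | (2R,3R)-3-(allyloxy)-8-(3-O-allyl-tetra-O-benzylepicatechin-4β-yl)-2-[3,4-bis(benzyloxy)phenyl]-5-methyl-3,4-dihydro-2H,7H-pyrano[4,3-b]pyran-7-one | C=CCO[C@@H]1[C@@H](C2=C3O[C@H](c4ccc(OCc5ccccc5)c(OCc5ccccc5)c4)[C@H](OCC=C)CC3=C(C)OC2=O)c2c(OCc3ccccc3)cc(OCc3ccccc3)cc2O[C@@H]1c1ccc(OCc2ccccc2)c(OCc2ccccc2)c1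
F6 | step 9 | (2S,3R)-2-(allyloxy)-3-[3,4-bis(benzyloxy)phenyl]-3-(triethylsilyloxy)propanal | CC[Si](CC)(CC)O[C@H](c1ccc(OCc2ccccc2)c(OCc2ccccc2)c1)[C@H](OCC=C)C=O
F7 | step 9 | methyl (4E,6R,7R)-6-(allyloxy)-7-[3,4-bis(benzyloxy)phenyl]-3-oxo-7-(triethylsilyloxy)hept-4-enoate | CC[Si](CC)(CC)O[C@H](c1ccc(OCc2ccccc2)c(OCc2ccccc2)c1)[C@H](OCC=C)/C=C/C(=O)CC(=O)OC
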